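**Remark on the chemistry:** the target has no stereocentre. The only stereochemical element in the route is the E geometry of enol ether 4, carried into keto esters 6 and 8, which places the ester cis to the γ-carbon.

## The problem

Target 13 is a flavone whose ring B and ring C are ordinary. The difficulty lies in ring A, a benzene without hydrogen: C4a (acyl), C5 (OMe), C6 (OMe), C7 (OH), C8 (OMe), C8a (O1). The five contiguous oxygens are in three different states (methyl ether, free phenol, ring-C ether) and must be told apart. The pattern runs against the intrinsic reactivity of 5,7-dioxygenated flavones: a 5-hydroxyl, hydrogen-bonded to the C4 carbonyl, is the last to be alkylated and a 5-methoxyl the first to be cleaved by Lewis acids, whereas the 7-hydroxyl is the most acidic and the first to be alkylated. Here C5 is methylated and C7 is free, so a late alkylation or dealkylation cannot set the pattern cleanly. There is no stereocentre; all control is regiochemical. The electron-rich polyoxygenated phenols on the way are oxidised by air under base, and the 5-methoxyl peri to the carbonyl will not survive strong Lewis acids.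

The feature that opens the problem is that C5, C7 and C8a are mutually meta, a phloroglucinol pattern. Their oxygens correspond to three oxidation levels of one six-carbon chain C8a–C4a–C5–C6–C7–C8: carboxyl at C8a, enol ether at C5, ketone at C7. C6 and C8 carry methoxyl as α-substituents and C4a is the lone CH. That chain, closed through the C7 oxygen onto C8a, is 2-pyranone 7, an isomer of ring-A phenol 10.

## Retrosynthesis

**13 ⇒ 10 + 11.** Ring C is cut at C4–C4a and O1–C2. This leaves 2,4,5-trimethoxybenzene-1,3-diol 10 and the commercial β-keto ester 11, which carries C2, C3, C4 and ring B. Cutting at the usual chalcone bonds would instead demand an acetophenone of ring A and two more steps. In 10 the only ring carbon with hydrogen is C4a, and the only hydroxyl ortho to it is the C8a hydroxyl, since C5 is already an ether. The forward thermal condensation can therefore acylate one carbon and close onto one oxygen only, and the C7 hydroxyl must stay free. Phenol 10 has nine carbons against nineteen in 13.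

**10 ⇒ 7 (key).** Ring A is cut at C8–C8a and C8a is reconnected to the oxygen on C7. The result is 4,5-dimethoxy-6-(methoxymethyl)-2H-pyran-2-one 7, an isomer of 10. This cut is preferred to its neighbours for two reasons:
- A cut at C4a–C5 (the polyketide Claisen direction) would deliver C5 as a ketone and hence a free 5-hydroxyl, losing the methyl ether.
- With the cut at C8–C8a, C5 is a preformed enol-ether carbon that is never attacked, C7 is a ketone carbon that becomes the free phenol, and C8a is the lactone carbon that becomes the second phenol.

The forward reaction asks methoxide to open the lactone to the methyl keto ester 8 and the terminal CH2OMe carbanion to re-close onto the ester (via dione 9). Pyranone 7 is a stable compound that can be purified and is made in one operation.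

**7 ⇒ 4 + 5.** The lactone C–O bond and the C6–C7 bond (flavone numbering) are cut. This gives the γ-dienolate of ethyl (2E)-3,4-dimethoxybut-2-enoate 4 and methoxyacetyl chloride 5, by way of the open-chain ethyl keto ester 6. A vinylogous Claisen acylation followed by lactonisation is the standard way to 4-methoxy-2-pyranones. It needs γ-selective acylation, which the 3-alkoxy group of such dienolates secures. The ester alkoxy group of 4 does not reach the target: it leaves as ethanol when 6 lactonises, and the lactone carbonyl of 7 is later taken up by methoxide as the methyl ester 8.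

**4 ⇒ 1 + 2.** The enol-ether C–O bond is cut. Commercial ethyl 4-methoxy-3-oxobutanoate 1 and trimethyl orthoformate 2 give 4 through ketal 3. This step fixes the C5 methoxyl of the target before any ring exists.

## Roads not taken

**Alternative 1:** the most obvious plan cuts only ring C (O1–C2 and C2–C3) and takes ring A intact.
- Forward: Claisen–Schmidt condensation of 1-[4-(benzyloxy)-2-hydroxy-3,5,6-trimethoxyphenyl]ethan-1-one A1 with 4-methoxybenzaldehyde gives chalcone A2. Oxidative cyclisation (I2, DMSO) gives 7-(benzyloxy)-5,6,8-trimethoxy-2-(4-methoxyphenyl)-4H-chromen-4-one A3, and hydrogenolysis gives 13.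
- Why the chosen plan is better: the three steps after A1 are safe, but A1 is the whole problem. Its hexasubstituted ring must be reached from a simpler phenol by a run of acylation, ring hydroxylation, selective methylations and a benzyl protection, each relying on small reactivity differences between neighbouring hydroxyls. The chosen plan has four steps in all, uses no protecting group and makes no selective O-alkylation.

**Alternative 2:** ring A is cut at C4a–C5 and C8–C8a for a Moore-type cyclobutenone ring expansion.
- Forward: 5-bromo-2-(4-methoxyphenyl)-4H-pyran-4-one A4 is lithiated, added to dimethyl squarate and trapped as the methyl ether, 2,3,4-trimethoxy-4-[6-(4-methoxyphenyl)-4-oxo-4H-pyran-3-yl]cyclobut-2-en-1-one A5. Thermal four-electron ring opening to a dienylketene and six-electron electrocyclisation onto the pyranone C2=C3 bond would build ring A in one step.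
- Why the chosen plan is better: the squarate carbons end as C5–C8 with the two methoxyl-bearing carbons in the middle (C6 and C7), and the free hydroxyl arises at the ketene carbon C8. The product is therefore the isomer 8-hydroxy-5,6,7-trimethoxy-2-(4-methoxyphenyl)-4H-chromen-4-one A6. Reaching 13 would need a squarate with two different alkoxy groups and a regioselective addition to one of two nearly equal carbonyls, for which the substrate offers no control element, followed by methylation and deprotection.

**Alternative 3:** ring A is taken as a symmetrical phloroglucinol.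
- Forward: thermal condensation of 2,4-dimethoxybenzene-1,3,5-triol A7 with 11 gives 5,7-dihydroxy-6,8-dimethoxy-2-(4-methoxyphenyl)-4H-chromen-4-one A8. Benzylation at the 7-hydroxyl gives A9, methylation of the chelated 5-hydroxyl gives A3, and hydrogenolysis gives 13.
- Why the chosen plan is better: symmetry erases the distinction between the C5 and C7 oxygens, which must then be restored against intrinsic reactivity by three extra steps. Triol A7 is also no easier to obtain than 10. In the chosen plan the same distinction is written into the oxidation levels of the chain.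

Key step: step 3

## Route

**Step 1**
Reactants: 1 ethyl 4-methoxy-3-oxobutanoate; 2 trimethyl orthoformate
Product: 4 ethyl (2E)-3,4-dimethoxybut-2-enoate, via dimethyl ketal 3 (not isolated)
Conditions: HC(OMe)3 (1.5 equiv), cat. H2SO4, neat, 25 °C; then distillation from cat. TsOH, 130 °C (−MeOH)
Reagents that add atoms: trimethyl orthoformate (2), COC(OC)OC
Why: Acid-catalysed ketalisation of the ketone by the orthoester and thermal loss of methanol from ketal 3 give the conjugated enol ether; the E isomer (methoxyl trans to the ester, CH2OMe cis to it) is the thermodynamic one for 3-alkoxy-2-enoates, as in the standard preparation of ethyl 3-methoxybut-2-enoate from ethyl acetoacetate, and running without added alcohol keeps the ethyl ester.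

**Step 2**
Reactants: 4 ethyl (2E)-3,4-dimethoxybut-2-enoate; 5 methoxyacetyl chloride
Product: 7 4,5-dimethoxy-6-(methoxymethyl)-2H-pyran-2-one, via open-chain ethyl keto ester 6 (not isolated)
Conditions: 4 (2.1 equiv), LiN(iPr)2 (2.1 equiv), THF, −78 °C; 5 (1 equiv), −78 to 0 °C; aq. NH4Cl; then cat. DBU, PhMe, 80 °C (−EtOH)
Reagents that add atoms: methoxyacetyl chloride (5), COCC(=O)Cl
Why: γ-Deprotonation of the E enol ether (CH2 syn to the ester carbonyl) gives the vinylogous ester dienolate, which is acylated at the γ-carbon (vinylogous Claisen acylation), the second equivalent of dienolate taking up the acidic proton of 6; the enol oxygen of 6 then lactonises onto the cis ethyl ester with loss of ethanol, the standard access to 4-methoxy-2-pyranones, and the labile stereocentre of 6 disappears.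

**Step 3**
Reactants: 7 4,5-dimethoxy-6-(methoxymethyl)-2H-pyran-2-one
Product: 10 2,4,5-trimethoxybenzene-1,3-diol, via open-chain methyl keto ester 8 (not isolated), via cyclohexenedione 9 (not isolated)
Conditions: NaOMe (4 equiv), MeOH, 130 °C, sealed tube, under argon; then 2 M HCl, 0 °C
Reagents that add atoms: none
Why: Methoxide adds to the lactone carbonyl of 7 and opens the ring to the enolate of methyl keto ester 8, whose E enoate holds the methyl ester cis to the chain; proton exchange in methanol gives the minor enolate at the terminal CH2OMe carbon, which attacks the ester carbonyl in a Dieckmann-type C-acylation, and loss of methoxide gives dione 9, whose two enolisations give the benzene ring as its bis(phenoxide). The closest known reaction type is the alkoxide-mediated isomerisation of 6-alkyl-4-methoxy-2-pyranones to 5-methoxyresorcinols, the laboratory form of the polyketide pyranone-to-phloroglucinol Claisen switch. The ring closes in the 6-(enolendo)-exo-trig mode. No stereocentre is made, and the two sp3 centres of 9 vanish on aromatisation. The step needs C- over O-cyclisation and cyclisation over retro-Claisen cleavage: O-cyclisation only returns 7 and is reversible, whereas C-cyclisation is made irreversible by aromatisation and double deprotonation, so the equilibrating mixture should drain to 10. All exchangeable alkoxy groups of 7 and 8 are methoxyl and the medium is methoxide in methanol, so ester and vinylogous-ester exchange are degenerate. The methylation pattern is fixed by oxidation level: the enol-ether carbon keeps its OMe (C5 of the target), the ketone carbon becomes the free OH between two methoxyls (C7), and the lactone carbon becomes the second OH (C8a).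

**Step 4**
Reactants: 10 2,4,5-trimethoxybenzene-1,3-diol; 11 ethyl 3-(4-methoxyphenyl)-3-oxopropanoate
Product: 13 7-hydroxy-5,6,8-trimethoxy-2-(4-methoxyphenyl)-4H-chromen-4-one (target), via aryl diketone 12 (not isolated)
Conditions: 11 (2 equiv), neat, 240 °C, under argon (−EtOH, −H2O)
Reagents that add atoms: ethyl 3-(4-methoxyphenyl)-3-oxopropanoate (11), CCOC(=O)CC(=O)c1ccc(OC)cc1
Why: Mentzer pyrone synthesis, as used for 5,7-dihydroxyflavones from phloroglucinol and ethyl aroylacetates: thermal C-acylation of the only free ring carbon of 10 (ortho to one hydroxyl, para to the other, ortho to a methoxyl) with loss of ethanol gives the o-hydroxyaryl β-diketone 12, which cyclodehydrates onto the only ortho hydroxyl; the other hydroxyl has no free ortho carbon, cannot enter ring C, and remains as the 7-OH.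

## Compound list

1 | ethyl 4-methoxy-3-oxobutanoate | CCOC(=O)CC(=O)COC | starting material
2 | trimethyl orthoformate | COC(OC)OC | starting material
3 | ethyl 3,3,4-trimethoxybutanoate | CCOC(=O)CC(OC)(OC)COC | intermediate (not isolated)
4 | ethyl (2E)-3,4-dimethoxybut-2-enoate | COC/C(OC)=C\C(=O)OCC | intermediate
5 | methoxyacetyl chloride | COCC(=O)Cl | starting material
6 | ethyl (2E)-3,4,6-trimethoxy-5-oxohex-2-enoate (racemic, enolisable at C4) | COCC(=O)C(OC)/C(OC)=C\C(=O)OCC | intermediate (not isolated)
7 | 4,5-dimethoxy-6-(methoxymethyl)-2H-pyran-2-one | COCc1oc(=O)cc(OC)c1OC | intermediate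
8 | methyl (2E)-3,4,6-trimethoxy-5-oxohex-2-enoate (racemic, enolisable at C4; present as its sodium enolate) | COCC(=O)C(OC)/C(OC)=C\C(=O)OC | intermediate (not isolated)
9 | 2,5,6-trimethoxycyclohex-4-ene-1,3-dione (mixture of enolisable diastereomers) | COC1C(=O)C=C(OC)C(OC)C1=O | intermediate (not isolated)
10 | 2,4,5-trimethoxybenzene-1,3-diol | COc1cc(O)c(OC)c(O)c1OC | intermediate
11 | ethyl 3-(4-methoxyphenyl)-3-oxopropanoate | CCOC(=O)CC(=O)c1ccc(OC)cc1 | starting material
12 | 1-(2,4-dihydroxy-3,5,6-trimethoxyphenyl)-3-(4-methoxyphenyl)propane-1,3-dione | COc1ccc(cc1)C(=O)CC(=O)c1c(O)c(OC)c(O)c(OC)c1OC | intermediate (not isolated)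
13 | 7-hydroxy-5,6,8-trimethoxy-2-(4-methoxyphenyl)-4H-chromen-4-one | COc1ccc(-c2cc(=O)c3c(OC)c(OC)c(O)c(OC)c3o2)cc1 | target

## Step count and risks

Total steps: 4. Longest linear sequence: 4 steps (1 → 4 → 7 → 10 → 13).

**Step 3 (key step).**
- What may go wrong: retro-Claisen cleavage of the open-chain keto ester 8 by methoxide attack at its ketone, which splits the chain back into its four-carbon enoate half and its two-carbon ester half. This can outrun the ring closure because the carbanion needed at the terminal CH2OMe is the less acidic site and the ester is a deactivated vinylogous carbonate. The mixture may also stall at the equilibrium between pyranone and ring-opened enolate.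
- Fallback: this changes the plan to late oxygenation of a preformed flavone. It sets out from 11 and rejoins the route at 13. Thermal condensation of 11 with commercial phloroglucinol (neat, 240 °C) should give 5,7-dihydroxy-2-(4-methoxyphenyl)-4H-chromen-4-one F1. Benzylation of the more acidic 7-hydroxyl (BnBr, K2CO3, acetone) should give 7-(benzyloxy)-5-hydroxy-2-(4-methoxyphenyl)-4H-chromen-4-one F2. Forcing methylation of the chelated 5-hydroxyl (Me2SO4, K2CO3, DMF, 60 °C) should give 7-(benzyloxy)-5-methoxy-2-(4-methoxyphenyl)-4H-chromen-4-one F3. Hydrogenolysis (H2, Pd/C, EtOAc) should give 7-hydroxy-5-methoxy-2-(4-methoxyphenyl)-4H-chromen-4-one F4. Bromination at both positions ortho to the free phenol (NBS, 2 equiv, DMF, 0 °C) should give 6,8-dibromo-7-hydroxy-5-methoxy-2-(4-methoxyphenyl)-4H-chromen-4-one F5. Ullmann-type double methoxylation (NaOMe, CuBr, DMF–MeOH, 110 °C) should then give 13.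

**Step 4.**
- What may go wrong: acylation on oxygen instead of carbon (especially at the unhindered hydroxyl that cannot cyclise), Pechmann-type closure through the ketone carbonyl instead of the ester carbonyl, or oxidative decomposition of the electron-rich phenol 10 at the high temperature.
- Fallback: this builds ring C stepwise through a chalcone. It sets out from 10 and rejoins at 13. Houben–Hoesch acylation of 10 (MeCN, ZnCl2, HCl, Et2O, then hot water) at its only free carbon should give 1-(2,4-dihydroxy-3,5,6-trimethoxyphenyl)ethan-1-one F6. Claisen–Schmidt condensation with 4-methoxybenzaldehyde (KOH, EtOH) should give (E)-1-(2,4-dihydroxy-3,5,6-trimethoxyphenyl)-3-(4-methoxyphenyl)prop-2-en-1-one F7. Oxidative cyclisation (cat. I2, DMSO, 120 °C) should then give 13, closing onto the only ortho hydroxyl.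

**Step 2.**
- What may go wrong: acylation of the dienolate on oxygen or at the α-carbon, a second acylation of the product enolate, or ketene formation from the acid chloride by the amide base. Each would lower the supply of keto ester 6 for lactonisation.
- Fallback: this uses a β-keto ester dianion and a late O-methylation in place of the enol-ether dienolate. It sets out from 1 and rejoins at 7. The dianion of 1 (NaH, then n-BuLi, THF, 0 °C) is acylated at the γ-carbon with N,2-dimethoxy-N-methylacetamide to give ethyl 4,6-dimethoxy-3,5-dioxohexanoate F8. Lactonisation (DBU, PhMe, 80 °C) should give 4-hydroxy-5-methoxy-6-(methoxymethyl)-2H-pyran-2-one F9. O-Methylation (Me2SO4, K2CO3, acetone) should then give 7.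

## Further compounds

F1 | step 3 | 5,7-dihydroxy-2-(4-methoxyphenyl)-4H-chromen-4-one | COc1ccc(cc1)-c1cc(=O)c2c(O)cc(O)cc2o1
F2 | step 3 | 7-(benzyloxy)-5-hydroxy-2-(4-methoxyphenyl)-4H-chromen-4-one | COc1ccc(cc1)-c1cc(=O)c2c(O)cc(OCc3ccccc3)cc2o1
F3 | step 3 | 7-(benzyloxy)-5-methoxy-2-(4-methoxyphenyl)-4H-chromen-4-one | COc1ccc(cc1)-c1cc(=O)c2c(OC)cc(OCc3ccccc3)cc2o1
F4 | step 3 | 7-hydroxy-5-methoxy-2-(4-methoxyphenyl)-4H-chromen-4-one | COc1ccc(cc1)-c1cc(=O)c2c(OC)cc(O)cc2o1
F5 | step 3 | 6,8-dibromo-7-hydroxy-5-methoxy-2-(4-methoxyphenyl)-4H-chromen-4-one | COc1ccc(cc1)-c1cc(=O)c2c(OC)c(Br)c(O)c(Br)c2o1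
F6 | step 4 | 1-(2,4-dihydroxy-3,5,6-trimethoxyphenyl)ethan-1-one | CC(=O)c1c(O)c(OC)c(O)c(OC)c1OC
F7 | step 4 | (E)-1-(2,4-dihydroxy-3,5,6-trimethoxyphenyl)-3-(4-methoxyphenyl)prop-2-en-1-one | COc1ccc(/C=C/C(=O)c2c(O)c(OC)c(O)c(OC)c2OC)cc1
F8 | step 2 | ethyl 4,6-dimethoxy-3,5-dioxohexanoate (racemic, enolisable) | COCC(=O)C(OC)C(=O)CC(=O)OCC
F9 | step 2 | 4-hydroxy-5-methoxy-6-(methoxymethyl)-2H-pyran-2-one | COCc1oc(=O)cc(O)c1OC
A1 | alternative 1 | 1-[4-(benzyloxy)-2-hydroxy-3,5,6-trimethoxyphenyl]ethan-1-one | CC(=O)c1c(O)c(OC)c(OCc2ccccc2)c(OC)c1OC
A2 | alternative 1 | (E)-1-[4-(benzyloxy)-2-hydroxy-3,5,6-trimethoxyphenyl]-3-(4-methoxyphenyl)prop-2-en-1-one | COc1ccc(/C=C/C(=O)c2c(O)c(OC)c(OCc3ccccc3)c(OC)c2OC)cc1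
A3 | alternative 1 | 7-(benzyloxy)-5,6,8-trimethoxy-2-(4-methoxyphenyl)-4H-chromen-4-one | COc1ccc(cc1)-c1cc(=O)c2c(OC)c(OC)c(OCc3ccccc3)c(OC)c2o1
A4 | alternative 2 | 5-bromo-2-(4-methoxyphenyl)-4H-pyran-4-one | COc1ccc(cc1)-c1cc(=O)c(Br)co1
A5 | alternative 2 | 2,3,4-trimethoxy-4-[6-(4-methoxyphenyl)-4-oxo-4H-pyran-3-yl]cyclobut-2-en-1-one (racemic) | COC1=C(OC)C(OC)(c2coc(-c3ccc(OC)cc3)cc2=O)C1=O
A6 | alternative 2 | 8-hydroxy-5,6,7-trimethoxy-2-(4-methoxyphenyl)-4H-chromen-4-one | COc1ccc(cc1)-c1cc(=O)c2c(OC)c(OC)c(OC)c(O)c2o1
A7 | alternative 3 | 2,4-dimethoxybenzene-1,3,5-triol | COc1c(O)cc(O)c(OC)c1O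
A8 | alternative 3 | 5,7-dihydroxy-6,8-dimethoxy-2-(4-methoxyphenyl)-4H-chromen-4-one | COc1ccc(cc1)-c1cc(=O)c2c(O)c(OC)c(O)c(OC)c2o1
A9 | alternative 3 | 7-(benzyloxy)-5-hydroxy-6,8-dimethoxy-2-(4-methoxyphenyl)-4H-chromen-4-one | COc1ccc(cc1)-c1cc(=O)c2c(O)c(OC)c(OCc3ccccc3)c(OC)c2o1
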